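The numbers in the tables were computed from invented constants; the scatter is artificial.

I wanted the other capture product at the end of each flask, and these recipes differ mainly in how fast intermediate is supplied.

| flask | starting material | first nucleophile | second nucleophile | temperature | remark | time |
|---|---|---|---|---|---|---|
| north-east | 0.20 M | 0.30 M | 0.30 M | 55 °C | run made earlier |  |
| north-west | 0.20 M | 0.20 M | 0.30 M | 66 °C | run made earlier |  |
| south | 0.20 M | 0.45 M | 0.30 M | 55 °C | run made earlier |  |
| west | 0.20 M | 0.30 M | 0.15 M | 66 °C | run made earlier |  |
| Wednesday's | 0.20 M | 0.300 M | 0.300 M | 60 °C | everything together at the start | 20 h |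
| Thursday's | 0.20 M | 0.300 M (fed, over 15 h) | 0.300 M |  | the addition at 40 °C, then warmed to 60 °C; the feed brings no volume worth counting | 20 h |
| Tuesday's | 0.20 M (fed, over 15 h) | 0.300 M | 0.300 M | 60 °C | all else is in the flask from the start; the feed brings no volume worth counting | 20 h |
| Sunday's | 0.20 M | 0.300 M (in portions, 4, over 15 h) | 0.300 M | 60 °C | first portion at the start, last at 15 h | 20 h |
| Saturday's | 0.20 M (fed, over 1.5 h) | 0.300 M | 0.300 M | 60 °C | all else is in the flask from the start; the feed brings no volume worth counting | 20 h |

| run | time / h | other capture product / % | target / % | starting material / % |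
|---|---|---|---|---|
| north-east | 2.50 | 24.1 | 5.5 | 69.7 |
| north-east | 8.00 | 35.7 | 30.1 | 32.7 |
| north-east | 12.0 | 35.2 | 44.8 | 17.2 |
| north-east | 20.0 | 35.7 | 57.6 | 6.1 |
| north-west | 5.00 | 43.5 | 44.6 | 8.6 |
| north-west | 10.0 | 44.8 | 54.7 | 1.0 |
| north-west | 15.0 | 44.9 | 55.9 | 0 |
| north-west | 20.0 | 44.7 | 56.2 | 0 |
| south | 1.50 | 14.8 | 2.7 | 80.5 |
| south | 4.00 | 29.4 | 13.7 | 56.0 |
| south | 8.00 | 34.2 | 33.3 | 31.8 |
| south | 20.0 | 35.4 | 59.9 | 6.3 |
| west | 2.50 | 37.0 | 30.8 | 29.5 |
| west | 8.00 | 37.7 | 60.9 | 1.8 |
| west | 12.0 | 36.7 | 62.4 | 0 |
| west | 20.0 | 36.8 | 63.7 | 0 |

(standard deviation of a reading: 0.5 percentage points)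

- on the list of suspects stand: starting material -> intermediate; first nucleophile + intermediate -> target; second nucleophile + intermediate -> other capture product; 2 second nucleophile -> homo dimer; first nucleophile <-> dormant form

- the flask that comes out highest in amount of other capture product, in percent of the starting material charged; "all alike" if 1.5 percentage points covers them all (Wednesday's / Thursday's / Tuesday's / Sunday's / Saturday's / all alike)
- amount of other capture product at the end, in percent of the starting material charged, Wednesday's
- amount of other capture product at the end, in percent of the starting material charged, Thursday's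
- amount of other capture product at the end, in percent of the starting material charged, Tuesday's
- amount of other capture product at the end, in percent of the starting material charged, Sunday's
- amount of other capture product at the end, in percent of the starting material charged, Saturday's

I built a ladder from the fast end. In the north-east run at 8.00 h, starting material, target and other capture product summed to 98.5%, so I took intermediate as captured soon after it formed.

The next rung was the second nucleophile. In that run other capture product read 35.7% at 8.00 h and 35.7% at 20.0 h, while starting material fell from 32.7% to 6.1%. Capture had stopped at 0.0714 M, against 0.30 M charged. I assigned the rest to homo dimer, a loss that goes with c(second nucleophile) squared. That concentration sets the order of the rate.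

Then came starting material. The first readings of the north-east and north-west runs gave 0.144 h⁻¹ at 55 °C and 0.491 h⁻¹ at 66 °C. I interpolated logarithmically, 0.455 of the way, to 0.252 h⁻¹, a half-life of 2.75 h. I treated this step as rate-limiting, so the supply is k times c(starting material): 0.0289 M h⁻¹ at 55 °C, 0.0981 M h⁻¹ in the north-west run, and 0.0504 M h⁻¹ for Wednesday's.

Tuesday's feed supplies 0.0133 M h⁻¹, less than Wednesday's start.

I took each plateau as a balance point and rescaled it, by the root of its own supply, to Wednesday's supply. The north-east plateau became 0.0943 M. The north-west plateau, 0.0894 M, became 0.0640 M. The south plateau read 35.4% against 35.7% in the north-east run, a gap of 0.3 percentage points beside a scatter of 0.5 points per reading, so I left first nucleophile out of the reckoning. Interpolated between the two rescaled plateaus, the reckoning gave 0.0791 M. This is the balance concentration, the c(second nucleophile) at which loss to homo dimer equals the supply of intermediate. At one temperature it grows with the root of the supply, and I read it as the capture product made.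

So I reckoned 39.5% for Wednesday's and for Sunday's, which has the same supply. For Tuesday's I reckoned 0.0407 M, or 20.3%.

The forecast named Sunday's highest, gave 39%, 31%, 14%, 42% and 31% in the asked order, and said “the second nucleophile dimerises before the feed arrives”, its Tuesday's figure standing below mine.

The flasks gave 39.3%, 28.4%, 13.2%, 41.7% and 28.7% in that order, with Sunday's highest.

    starting material → intermediate (k = 7.00 × 10⁻⁵ s⁻¹, Ea = 103 kJ mol⁻¹)
    first nucleophile + intermediate → target (k = 0.00810 M⁻¹ s⁻¹, Ea = 49.0 kJ mol⁻¹)
    second nucleophile + intermediate → other capture product (k = 0.140 M⁻¹ s⁻¹, Ea = 68.0 kJ mol⁻¹)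
    2 second nucleophile → homo dimer (k = 0.00150 M⁻¹ s⁻¹, Ea = 68.0 kJ mol⁻¹)
    first nucleophile ⇌ dormant form (K = 0.840, k = 7.80 × 10⁻⁵ s⁻¹, Ea = 98.0 kJ mol⁻¹, ΔH = −36.0 kJ mol⁻¹)
    (constants at 60 °C)

Wednesday's held 0.0787 M of other capture product against my 0.0791 M. Tuesday's held 0.0265 M against my 0.0407 M, so the batch reading ran high on the fed flask, by a factor of 1.54. I then applied the root of the supply to a neighbour. The neighbour is Tuesday's with 0.080 M of starting material, so its supply is lower by a factor of 2.50. Scaling Tuesday's result gave 20.9% of that charge. The neighbour ended at 23.1%.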